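(Its constants stand for no real mixture; the flask was simulated.)

From the first moment after charging, the free catalyst of this flask stands at balance with the resting dimer and the substrate starts turning into intermediate. The question here is how much of that intermediate has already left when 5.0 % of the substrate are converted.

substrate 0.020 M; partner 0.0300 M; free catalyst 46 µM; second catalyst 0.18 mM

    intermediate → decomposed reagent (k1 = 0.0013 /min)
    2 free catalyst ⇌ resting dimer, settled at all times (K2 = 41000 /M)
    substrate + free catalyst ⇌ free catalyst + intermediate (K3 = 0.47, k3 = 200 /M/min)
    partner + second catalyst + intermediate → second catalyst + target (k4 = 950 /M²/min)

1. the form that holds most of the catalyst when 5.0 % of the substrate are converted (resting dimer / free catalyst)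
2. its share of the catalyst then
3. apparent order in partner when 5.0 % of the substrate are converted (percent change of the rate of making target for one percent more partner charged)
4. factor on the rate of making target when 5.0 % of the substrate are converted if free catalyst is charged twice over

- a doubled species enters its step squared and goes two at a time
- "the catalyst" is free catalyst with its forms; second catalyst is a second catalyst
- a form made of two catalysts counts as two
- charge of substrate (flask): 0.020 M

The reckoning here, made by hand, goes up a ladder of times. The dimer balance, kept at all times, comes first: with the dimer counted as two catalysts, the charge of 46 µM splits into 18.4 µM of free catalyst, so the resting dimer, the resting state here, holds 60.1 % of the catalyst, more than the free form.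

The next rung is the time to the moment asked about, called the mark here, and it is read from the fraction of substrate left. Leaving aside the return of intermediate, that fraction decays at 0.220 /h, so it reaches the mark, 95.0 % left, after 0.233 h.

Intermediate has two exits. Draining to target runs pseudo-first-order at 0.308 /h, a lifetime of 3.25 h, and decomposition has a lifetime of 12.8 h. The mark comes far sooner than the first of these, so intermediate made at a nearly even pace has an average age of half the mark time. The quantity to carry is the leak, the share of converted substrate that has already left intermediate at the mark: both exit constants together times that average age, 4.49 %. Nearly all the converted substrate therefore still stands as intermediate. Partner acts through the draining part of the leak, which puts the order in partner at 0.964.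

The forecast names the resting dimer with 60 % (58 % to 62 %), an order of 0.96 (0.92 to 1) and a factor of 1.02 (0.98 to 1.08) on doubling, holding of the intermediate that “its level is set by the conversion itself”.

The simulation gives the resting dimer with 60.1 %, an order of 0.96 and a factor of 1.02. This flask reached the mark at 0.246 h, against the 0.233 h reckoned. In the flask charged with twice the free catalyst, the balance is reckoned at 27.9 µM of free catalyst, and the reckoned leak scales inversely with the free catalyst, to 2.95 %. By this reckoning the intermediate standing at the mark in that flask, and with it the rate of making target, changes by the factor 1.02.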